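Ring B (C1 quaternary epoxide carbon, C2 epoxide CH, C3 carbinol, C4 bearing CH2OH, C5 =CH, C6 carbinol) is cut into C2–C5 and C6–C1. C6(OH)–C1(O)–C1′(OH) is a masked dihydroxyacetone: the cyclic enol ether (C6=C1) of a glucose-derived 1,3-dioxan-5-one adds to methyl coumalate (C2–C5, ester on C4) in an inverse-demand Diels–Alder reaction. CO2 loss gives a cyclohexadiene with C5–C6 and C1–C2 formed, C1 and C6 set from C1′, and C4=C5 in place. Directed epoxidation and Payne transposition then make the former ketone oxygen the epoxide oxygen; a late Suzuki coupling adds ring A.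

Key step: step 5

Conventions: ring B locants are C1–C6 as above; the side chain is C1′ (carbinol) to C5′. The "upper face" of ring B is the face that carries the C1–C1′ bond and the C3 and C6 oxygens in the target; the epoxide oxygen lies on the lower face.
Remark: commercial 4,6-O-benzylidene-D-glucopyranose is taken as its anomeric mixture, since C1 and C2 of the sugar are excised in step 1. Lactone 9 is drawn as the endo-silyloxy adduct; endo and exo adducts converge on 10.

**Ring B fragment**

Step 1
Reactants: 1 4,6-O-benzylidene-D-glucopyranose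
Product: 4 (2R,4S,5R)-4-(hydroxymethyl)-2-phenyl-1,3-dioxan-5-ol, via 3-O-formyl-2,4-O-benzylidene-D-erythrose 2 (not isolated), via 2,4-O-benzylidene-D-erythrose 3 (not isolated)
Conditions: NaIO4 (2.1 equiv), NaHCO3, H2O, 0 °C to rt; then NaBH4, EtOH/H2O, 0 °C
Reagents that add atoms: none
Why: Periodate (Malaprade) cleavage of the C1–C2 and C2–C3 glycol bonds excises two sugar carbons, the formate ester hydrolyses in the buffered medium and borohydride reduces the aldehyde, so the two dioxane stereocentres (future C1′ and the acetal carbon) come unchanged from D-glucose.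

Step 2
Reactants: 4 (2R,4S,5R)-4-(hydroxymethyl)-2-phenyl-1,3-dioxan-5-ol
Product: 5 (2R,4S,5R)-2-phenyl-4-[(triethylsilyloxy)methyl]-1,3-dioxan-5-ol
Conditions: Et3SiCl (1.05 equiv), imidazole, CH2Cl2, −40 °C
Reagents that add atoms: chlorotriethylsilane, CC[Si](Cl)(CC)CC
Why: Silylation, in which the primary hydroxyl should react much faster than the ring secondary hydroxyl at low temperature.

Step 3
Reactants: 5 (2R,4S,5R)-2-phenyl-4-[(triethylsilyloxy)methyl]-1,3-dioxan-5-ol
Product: 6 (2R,4S)-2-phenyl-4-[(triethylsilyloxy)methyl]-1,3-dioxan-5-one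
Conditions: Dess–Martin periodinane, CH2Cl2, rt
Reagents that add atoms: none
Why: Dess–Martin oxidation gives the 1,3-dioxan-5-one under non-basic conditions that should leave the α-stereocentre (future C1′) and the primary silyl ether untouched.

Step 4
Reactants: 6 (2R,4S)-2-phenyl-4-[(triethylsilyloxy)methyl]-1,3-dioxan-5-one
Product: 7 (2R,4S)-2-phenyl-5-(triethylsilyloxy)-4-[(triethylsilyloxy)methyl]-4H-1,3-dioxine
Conditions: LiN(SiMe3)2, Et3SiCl (in situ quench), THF, −78 °C
Reagents that add atoms: chlorotriethylsilane, CC[Si](Cl)(CC)CC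
Why: Kinetic deprotonation by the hindered amide at the unsubstituted α-methylene (future C6) rather than the substituted methine, with in situ O-silylation, should give the cyclic enol ether C6=C1 with C1′ intact (regioselective silyl enol ether formation).

Step 5
Reactants: 7 (2R,4S)-2-phenyl-5-(triethylsilyloxy)-4-[(triethylsilyloxy)methyl]-4H-1,3-dioxine; 8 methyl coumalate (methyl 2-oxo-2H-pyran-5-carboxylate)
Product: 10 methyl 2-phenyl-4a-(triethylsilyloxy)-4-[(triethylsilyloxy)methyl]-4a,8a-dihydro-4H-1,3-benzodioxine-7-carboxylate (cis-fused; C1–OSi lower face, C1–C1′ and C6–O upper face), via bicyclic lactone 9 (not isolated)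
Conditions: toluene, 2,6-di-tert-butylpyridine (0.1 equiv), BHT (cat.), 120 °C, sealed tube
Reagents that add atoms: none
Why: This is an inverse-electron-demand Diels–Alder reaction of an electron-poor 2-pyrone with an electron-rich enol ether followed by retro-[4+2] loss of CO2, the known behaviour of coumalates toward enol ethers and 1,3-dioxoles. Ring B is closed by a suprafacial [4+2] cycloaddition that gives the oxabicyclo[2.2.2]octene lactone 9, whose bridge then leaves as CO2, so that the C2=C3/C4=C5 diene with the ester on C4 remains. The step needs the regiochemistry in which enol-ether carbon C6 bonds to pyrone C-6 (future C5) and C1 to pyrone C-3 (future C2); this is secured because C6 is the β-carbon of the silyl enol ether, developing charge is best stabilised at the silyloxy- and alkyl-substituted C1, and the ester makes pyrone C-6 the electrophilic terminus. C1 and C6 are set cis by the suprafacial addition and their absolute sense by C1′: the equatorial 2-phenyl group locks the dioxin half-chair, and the pyrone should add anti to the neighbouring silyloxymethyl group with bond formation leading at C6 along the axial trajectory. C1 carries no hydrogen, so aromatisation requires loss of silanol and is held back by the hindered base and the moderate temperature.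

Step 6
Reactants: 10 diene ester (bis-silyl ether)
Product: 11 methyl 4-(hydroxymethyl)-2-phenyl-4a-(triethylsilyloxy)-4a,8a-dihydro-4H-1,3-benzodioxine-7-carboxylate (configuration as 10)
Conditions: PPTS (0.1 equiv), MeOH/CH2Cl2, 0 °C
Reagents that add atoms: none
Why: Acid-catalysed methanolysis should remove the unhindered primary triethylsilyl ether much faster than the tertiary one at C1 (selective desilylation), unveiling the hydroxyl that directs step 7.

Step 7
Reactants: 11 primary alcohol diene
Product: 12 C2–C3 epoxide of 11 (epoxide oxygen on the upper face, syn to the C1–C1′ bond, anti to the C1 silyloxy group)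
Conditions: VO(acac)2 (5 mol %), t-BuOOH, CH2Cl2, 0 °C to rt
Reagents that add atoms: tert-butyl hydroperoxide, CC(C)(C)OO
Why: Vanadium-catalysed hydroxyl-directed epoxidation, in which the bishomoallylic C2′ hydroxyl, held above C2=C3 because C1′ sits pseudo-axial on the upper face, should deliver oxygen to that face of the more electron-rich, non-ester-bearing alkene and so set C2 and C3.

Step 8
Reactants: 12 epoxy alcohol
Product: 13 the corresponding C2′ aldehyde (4-carbaldehyde; other centres as 12)
Conditions: Dess–Martin periodinane, NaHCO3, CH2Cl2, 0 °C to rt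
Reagents that add atoms: none
Why: Buffered Dess–Martin oxidation of the primary alcohol should give the α-alkoxy aldehyde without epimerising C1′ or opening the vinyl epoxide.

Step 9
Reactants: 13 aldehyde
Product: 14 methyl ester bearing the (Z)-2-iodoprop-1-enyl group at C1′ (iodine cis to C1′; C2–C3 epoxide and C1–OSiEt3 retained)
Conditions: EtPPh3I, n-BuLi, THF, rt; I2, −78 °C; NaN(SiMe3)2, −20 °C; then 13, −78 °C
Reagents that add atoms: ethyltriphenylphosphonium iodide, CC[P+](c1ccccc1)(c1ccccc1)c1ccccc1.[I-]; iodine, II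
Why: Wittig olefination with (1-iodoethylidene)triphenylphosphorane (Stork–Zhao type) should give the trisubstituted (Z)-2-iodoalkene under kinetic control at low temperature, where addition to the aldehyde outruns enolisation.

Step 10
Reactants: 14 (Z)-vinyl iodide with C2–C3 epoxide
Product: 16 methyl ester with the C1–C2 epoxide on the lower face and a free C3 hydroxyl on the upper face (benzylidene acetal and vinyl iodide retained), via desilylated C2–C3 epoxy alcohol 15 (not isolated)
Conditions: Bu4NF (1.1 equiv), THF, −20 to 0 °C; then aq. NH4Cl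
Reagents that add atoms: none
Why: Fluoride cleaves the tertiary silyl ether and the C1 alkoxide opens the adjacent epoxide at C2 from the lower face with inversion (Payne rearrangement), which should favour the more substituted C1–C2 epoxide and the secondary allylic C3 alkoxide, C3 keeping its configuration.

Step 11
Reactants: 16 epoxy alcohol ester
Product: 17 the corresponding diol (C4–CH2OH; C3–OH)
Conditions: i-Bu2AlH (4 equiv), CH2Cl2, −78 °C; aq. potassium sodium tartrate (KNaC4H4O6)
Reagents that add atoms: none
Why: i-Bu2AlH reduces the conjugated methyl ester 1,2 to the primary allylic alcohol at −78 °C, where epoxide, acetal and vinyl iodide should not react.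

Step 12
Reactants: 17 benzylidene-protected diol
Product: 18 4-(hydroxymethyl)-1-[(1S,2Z)-1-hydroxy-3-iodobut-2-en-1-yl]-7-oxabicyclo[4.1.0]hept-3-ene-2,5-diol (ring B configuration as in the target)
Conditions: camphorsulfonic acid (0.2 equiv), MeOH, 0 °C to rt
Reagents that add atoms: none
Why: Acid-catalysed transacetalisation with methanol removes the benzylidene acetal under conditions that should be too mild to open the oxygen-flanked, electron-poor epoxide.

**Ring A fragment**

Step 13
Reactants: 19 geranyl acetate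
Product: 20 (2E)-5-[(2R)-3,3-dimethyloxiran-2-yl]-3-methylpent-2-en-1-yl acetate
Conditions: D-fructose-derived Shi ketone (0.3 equiv), Oxone (KHSO5), K2CO3, Bu4NHSO4, MeCN/dimethoxymethane/aq. borate buffer, 0 °C
Reagents that add atoms: potassium peroxymonosulfate, [K+].[O-]S(=O)(=O)OO
Why: Shi epoxidation, in which the chiral dioxirane attacks the electron-rich 6,7-alkene (the 2,3-alkene is deactivated by the allylic acetate) through a spiro transition state that should give the (R)-epoxide.

Step 14
Reactants: 20 (R)-6,7-epoxygeranyl acetate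
Product: 21 [(1S,5R)-5-hydroxy-2,6,6-trimethylcyclohex-2-en-1-yl]methyl acetate
Conditions: ZrCl4 (promoter), CH2Cl2, 0 °C to rt
Reagents that add atoms: none
Why: Lewis-acid-promoted epoxide–olefin cyclisation through a chair-like transition state places hydroxyl and acetoxymethyl groups equatorial (cis), the carbinol configuration comes from the epoxide carbon whose C–O bond is kept, and proton loss should give the endocyclic alkene.

Step 15
Reactants: 21 hydroxy acetate
Product: 22 [(1S,5R)-2,6,6-trimethyl-5-(triethylsilyloxy)cyclohex-2-en-1-yl]methyl acetate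
Conditions: Et3SiOTf, 2,6-lutidine, CH2Cl2, −78 °C
Reagents that add atoms: triethylsilyl trifluoromethanesulfonate, CC[Si](CC)(CC)OS(=O)(=O)C(F)(F)F
Why: Silylation of the hindered secondary alcohol with the silyl triflate, needed so that the later aldehyde cannot close to a bicyclic lactol.

Step 16
Reactants: 22 silyl ether acetate
Product: 23 [(1S,5R)-2,6,6-trimethyl-5-(triethylsilyloxy)cyclohex-2-en-1-yl]methanol
Conditions: K2CO3 (cat.), MeOH, rt
Reagents that add atoms: none
Why: Base-catalysed transesterification removes the primary acetate while the silyl ether is stable.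

Step 17
Reactants: 23 primary alcohol
Product: 24 (1S,5R)-2,6,6-trimethyl-5-(triethylsilyloxy)cyclohex-2-ene-1-carbaldehyde
Conditions: Dess–Martin periodinane, NaHCO3, CH2Cl2, 0 °C
Reagents that add atoms: none
Why: Buffered Dess–Martin oxidation should limit epimerisation or conjugation of the β,γ-unsaturated aldehyde, which is used at once.

Step 18
Reactants: 24 aldehyde
Product: 25 4,4,5,5-tetramethyl-2-[(E)-2-[(1S,5R)-2,6,6-trimethyl-5-(triethylsilyloxy)cyclohex-2-en-1-yl]ethenyl]-1,3,2-dioxaborolane
Conditions: CrCl2 (8 equiv), Cl2CHB(pin), LiI, THF, rt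
Reagents that add atoms: 2-(dichloromethyl)-4,4,5,5-tetramethyl-1,3,2-dioxaborolane, ClC(Cl)B1OC(C)(C)C(C)(C)O1
Why: Takai–Utimoto olefination through a geminal dichromium boryl species should give the (E)-alkenyl pinacol boronate under non-basic conditions that preserve the α-stereocentre.

Step 19
Reactants: 25 silyl-protected boronate
Product: 26 2-[(E)-2-[(1S,5R)-5-hydroxy-2,6,6-trimethylcyclohex-2-en-1-yl]ethenyl]-4,4,5,5-tetramethyl-1,3,2-dioxaborolane
Conditions: PPTS, MeOH, rt
Reagents that add atoms: none
Why: Acid-catalysed methanolysis of the triethylsilyl ether, which the alkenyl pinacol boronate should tolerate.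

**Fragment union**

Step 20
Reactants: 18 tetraol (Z)-vinyl iodide; 26 (E)-alkenyl boronate
Product: 27 CNP0389279.1, (1R,2S,5R,6S)-4-(hydroxymethyl)-1-[(1S,2Z,4E)-1-hydroxy-5-[(1S,5R)-5-hydroxy-2,6,6-trimethylcyclohex-2-en-1-yl]-3-methylpenta-2,4-dien-1-yl]-7-oxabicyclo[4.1.0]hept-3-ene-2,5-diol
Conditions: Pd(dppf)Cl2 (5 mol %), K3PO4, THF/H2O (degassed), rt
Reagents that add atoms: none
Why: Suzuki–Miyaura coupling proceeds with retention at both alkenes to give the (2′Z,4′E)-diene, and the free hydroxyls and the epoxide should tolerate the mild aqueous base at room temperature.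

**Compound list**

1 | 4,6-O-benzylidene-D-glucopyranose (anomeric mixture) | OC1O[C@@H]2CO[C@@H](c3ccccc3)O[C@H]2[C@H](O)[C@H]1O | starting material
2 | 3-O-formyl-2,4-O-benzylidene-D-erythrose | O=C[C@@H]1O[C@H](c2ccccc2)OC[C@H]1OC=O | intermediate
3 | 2,4-O-benzylidene-D-erythrose | O=C[C@@H]1O[C@H](c2ccccc2)OC[C@H]1O | intermediate
4 | (2R,4S,5R)-4-(hydroxymethyl)-2-phenyl-1,3-dioxan-5-ol | OC[C@@H]1O[C@H](c2ccccc2)OC[C@H]1O | intermediate
5 | (2R,4S,5R)-2-phenyl-4-[(triethylsilyloxy)methyl]-1,3-dioxan-5-ol | CC[Si](CC)(CC)OC[C@@H]1O[C@H](c2ccccc2)OC[C@H]1O | intermediate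
6 | (2R,4S)-2-phenyl-4-[(triethylsilyloxy)methyl]-1,3-dioxan-5-one | CC[Si](CC)(CC)OC[C@@H]1O[C@H](c2ccccc2)OCC1=O | intermediate
7 | (2R,4S)-2-phenyl-5-(triethylsilyloxy)-4-[(triethylsilyloxy)methyl]-4H-1,3-dioxine | CC[Si](CC)(CC)OC[C@@H]1O[C@H](c2ccccc2)OC=C1O[Si](CC)(CC)CC | intermediate
8 | methyl coumalate | COC(=O)C1=COC(=O)C=C1 | starting material
9 | bicyclic lactone cycloadduct (2-oxabicyclo[2.2.2]oct-5-en-3-one, endo-silyloxy) | CC[Si](CC)(CC)OC[C@@H]1O[C@H](c2ccccc2)O[C@H]2[C@H]3OC(=O)[C@H](C=C3C(=O)OC)[C@@]12O[Si](CC)(CC)CC | intermediate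
10 | methyl 2-phenyl-4a-(triethylsilyloxy)-4-[(triethylsilyloxy)methyl]-4a,8a-dihydro-4H-1,3-benzodioxine-7-carboxylate (cis-fused) | CC[Si](CC)(CC)OC[C@@H]1O[C@H](c2ccccc2)O[C@H]2C=C(C(=O)OC)C=C[C@@]12O[Si](CC)(CC)CC | intermediate
11 | 4-(hydroxymethyl) analogue of 10 | OC[C@@H]1O[C@H](c2ccccc2)O[C@H]2C=C(C(=O)OC)C=C[C@@]12O[Si](CC)(CC)CC | intermediate
12 | C2–C3 epoxide of 11 (upper face) | OC[C@@H]1O[C@H](c2ccccc2)O[C@H]2C=C(C(=O)OC)[C@H]3O[C@H]3[C@@]12O[Si](CC)(CC)CC | intermediate
13 | C2′ aldehyde from 12 | O=C[C@@H]1O[C@H](c2ccccc2)O[C@H]2C=C(C(=O)OC)[C@H]3O[C@H]3[C@@]12O[Si](CC)(CC)CC | intermediate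
14 | (Z)-2-iodoprop-1-enyl compound from 13 | I/C(C)=C\[C@@H]1O[C@H](c2ccccc2)O[C@H]2C=C(C(=O)OC)[C@H]3O[C@H]3[C@@]12O[Si](CC)(CC)CC | intermediate
15 | C1 tertiary alcohol with C2–C3 epoxide | I/C(C)=C\[C@@H]1O[C@H](c2ccccc2)O[C@H]2C=C(C(=O)OC)[C@H]3O[C@H]3[C@@]12O | intermediate
16 | C1–C2 epoxide (lower face), C3 alcohol, methyl ester | I/C(C)=C\[C@@H]1O[C@H](c2ccccc2)O[C@H]2C=C(C(=O)OC)[C@@H](O)[C@@H]3O[C@]123 | intermediate
17 | diol from 16 (C4–CH2OH) | I/C(C)=C\[C@@H]1O[C@H](c2ccccc2)O[C@H]2C=C(CO)[C@@H](O)[C@@H]3O[C@]123 | intermediate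
18 | 4-(hydroxymethyl)-1-[(1S,2Z)-1-hydroxy-3-iodobut-2-en-1-yl]-7-oxabicyclo[4.1.0]hept-3-ene-2,5-diol | I/C(C)=C\[C@H](O)[C@]12O[C@H]1[C@H](O)C(CO)=C[C@@H]2O | intermediate
19 | geranyl acetate | CC(C)=CCC/C(C)=C/COC(C)=O | starting material
20 | (2E)-5-[(2R)-3,3-dimethyloxiran-2-yl]-3-methylpent-2-en-1-yl acetate | CC(=O)OC/C=C(\C)CC[C@H]1OC1(C)C | intermediate
21 | [(1S,5R)-5-hydroxy-2,6,6-trimethylcyclohex-2-en-1-yl]methyl acetate | CC1=CC[C@@H](O)C(C)(C)[C@H]1COC(C)=O | intermediate
22 | [(1S,5R)-2,6,6-trimethyl-5-(triethylsilyloxy)cyclohex-2-en-1-yl]methyl acetate | CC1=CC[C@@H](O[Si](CC)(CC)CC)C(C)(C)[C@H]1COC(C)=O | intermediate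
23 | [(1S,5R)-2,6,6-trimethyl-5-(triethylsilyloxy)cyclohex-2-en-1-yl]methanol | CC1=CC[C@@H](O[Si](CC)(CC)CC)C(C)(C)[C@H]1CO | intermediate
24 | (1S,5R)-2,6,6-trimethyl-5-(triethylsilyloxy)cyclohex-2-ene-1-carbaldehyde | CC1=CC[C@@H](O[Si](CC)(CC)CC)C(C)(C)[C@H]1C=O | intermediate
25 | (E)-alkenyl pinacol boronate, silyl-protected | CC1=CC[C@@H](O[Si](CC)(CC)CC)C(C)(C)[C@H]1/C=C/B1OC(C)(C)C(C)(C)O1 | intermediate
26 | (E)-alkenyl pinacol boronate, free hydroxyl | CC1=CC[C@@H](O)C(C)(C)[C@H]1/C=C/B1OC(C)(C)C(C)(C)O1 | intermediate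
27 | CNP0389279.1 | CC1=CC[C@@H](O)C(C)(C)[C@H]1/C=C/C(C)=C\[C@H](O)[C@]12O[C@H]1[C@H](O)C(CO)=C[C@@H]2O | target

Total step count: 20. Longest linear sequence: 13 steps (steps 1–12 and 20).

**Steps most likely to fail**

1. Step 5. The trisubstituted enol ether may add too slowly to the pyrone, or the dihydroarene may aromatise by loss of triethylsilanol at the temperature needed for CO2 extrusion. The fallback sets out from 7 and comes back at 10, forming the same two bonds without an extrusion step. Enol ether 7 would be heated in toluene at 110 °C with methyl 3-sulfolene-3-carboxylate, which releases SO2 and methyl 2-methylidenebut-3-enoate F1. Its cycloaddition in the para orientation, with the same facial control, would give the cyclohex-3-ene ester adduct F2, which cannot aromatise. Deprotonation at C2 (LiN(i-Pr)2, THF/HMPA, −78 °C) and α-bromination of the dienolate with CBr4 would give the allylic α-bromo ester F3, and dehydrobromination toward C5 with DBU would return diene 10.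

2. Step 10. The epoxide migration may stop at an unfavourable equilibrium position, or the fluoride-generated alkoxide may trigger vinylogous elimination toward an arene. The fallback sets out from 14 and comes back at 17, separating desilylation from the transposition and making the latter irreversible. HF·pyridine (THF, 0 °C) would convert 14 into tertiary alcohol 15, now isolated. NaH (1.05 equiv) and Ac2O in THF at −40 °C would then trap the rearranged secondary alkoxide as the C3 acetate F4. i-Bu2AlH would cleave the acetate and reduce the methyl ester together, returning diol 17.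

3. Step 20. Base-induced epoxide migration in the unprotected epoxy tetraol, or protodeboronation, may erode the coupling. The fallback sets out from 24 and 18 and comes back at 27 through a base-free Stille coupling. Aldehyde 24 would be treated with CrCl2 and Bu3SnCHBr2 (LiI, THF/DMF) to give the silyl-protected (E)-alkenylstannane F5. Bu4NF would remove the silyl ether to give the hydroxy (E)-alkenylstannane F6, which would be coupled with iodide 18 under Pd2(dba)3/AsPh3 in N-methylpyrrolidone at rt to give 27.

Further compounds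
F1 | step 5 | methyl 2-methylidenebut-3-enoate | C=CC(=C)C(=O)OC
F2 | step 5 | cyclohex-3-ene ester adduct (ring B C3=C4, ester on C4; other centres as 10) | CC[Si](CC)(CC)OC[C@@H]1O[C@H](c2ccccc2)O[C@H]2CC(C(=O)OC)=CC[C@@]12O[Si](CC)(CC)CC
F3 | step 5 | allylic α-bromo ester (bromine and ester on C4, C2=C3; either C4 epimer) | CC[Si](CC)(CC)OC[C@@H]1O[C@H](c2ccccc2)O[C@H]2CC(Br)(C(=O)OC)C=C[C@@]12O[Si](CC)(CC)CC
F4 | step 10 | C3 acetate of 16 | I/C(C)=C\[C@@H]1O[C@H](c2ccccc2)O[C@H]2C=C(C(=O)OC)[C@@H](OC(C)=O)[C@@H]3O[C@]123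
F5 | step 20 | tributyl[(E)-2-[(1S,5R)-2,6,6-trimethyl-5-(triethylsilyloxy)cyclohex-2-en-1-yl]ethenyl]stannane | CC1=CC[C@@H](O[Si](CC)(CC)CC)C(C)(C)[C@H]1/C=C/[Sn](CCCC)(CCCC)CCCC
F6 | step 20 | tributyl[(E)-2-[(1S,5R)-5-hydroxy-2,6,6-trimethylcyclohex-2-en-1-yl]ethenyl]stannane | CC1=CC[C@@H](O)C(C)(C)[C@H]1/C=C/[Sn](CCCC)(CCCC)CCCC
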